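**Plan**

- Retrosynthesis: (a) the ring bond C4–C5 of the 1,2-dioxane is cut last, back to an acyclic tertiary/secondary dialkyl peroxide with CH2I on C6 and a vinyl group on C3; (b) the C3'–C4' bond between the two trisubstituted alkenes of the 2,4-dimethyl-6-phenylhexa-2,4-dienyl side chain (cross-coupling); (c) O2–C3 (conjugate addition of a hydroperoxide to a dienal); (d) O1–C6 (perhydrolysis of a 2,2-disubstituted epoxide).
- Forward: the C6 fragment is built from (S)-2-methylglycidol (alkynylation, carboalumination–iodination, epoxide), opened with H2O2, joined to the C1–C4 unit by enal peroxidation, oxidised and esterified, CH2OH is turned into CH2I, the diene is completed by Negishi coupling, and the ring is closed last.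
- Stereochemistry: C6 from the glycidol through invertive epoxide perhydrolysis; C3 by catalyst-controlled peroxidation; C4 in the ring closure, relayed from C3 through a chair transition state; both alkenes from syn carbo-/hydrometalation and stereoretentive coupling.
- Enabling feature: the O1–O2 bridge ties C6 to C3, so the C6-bound methylene carbon (C5) and the inner vinyl carbon on C3 (C4) stand in a 3,4-dioxahept-6-enyl relationship; a radical at C5 closes the six-membered ring O1–O2–C3–C4–C5–C6 at C4, and the terminal vinyl carbon becomes the C4 methyl group.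

Key step: step 10

Remark: ring atoms are numbered O1–O2–C3–C4–C5–C6 (C3 bears CH2CO2Me, C4 the methyl group, C6 the methyl group and the side chain); (S)-2-methylglycidol, (2E)-penta-2,4-dienal and 1-phenyl-2-butyne are assumed to be purchased.

**Route**

Step 1
Reactants: 1 (S)-2-methylglycidol, [(2S)-2-methyloxiran-2-yl]methanol
Product: 2 (2R)-2-methylpent-4-yne-1,2-diol
Conditions: LiC≡CH·H2NCH2CH2NH2 (2.5 equiv), DMSO, 15 °C to rt; then H2O
Reagents that add atoms: lithium acetylide ethylenediamine complex, [Li+].[C-]#C.NCCN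
Why: SN2 opening of the epoxide by acetylide at the unsubstituted ring carbon; the quaternary stereocentre is not touched and is carried over (the descriptor changes only because the priorities change).

Step 2
Reactants: 2 (2R)-2-methylpent-4-yne-1,2-diol
Product: 4 (2R,4E)-5-iodo-2,4-dimethylpent-4-ene-1,2-diol, via alkenylalane 3 (not isolated)
Conditions: AlMe3 (4 equiv), Cp2ZrCl2 (0.25 equiv), CH2Cl2, 0 °C to rt; then I2, THF, −30 °C; aqueous work-up
Reagents that add atoms: trimethylaluminium, C[Al](C)C; iodine, II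
Why: Zirconium-catalysed carboalumination (Negishi carboalumination) adds Me and Al syn with Me on the internal alkyne carbon, the two hydroxyls being carried as aluminium alkoxides, and iododealumination with retention should give the (E)-alkenyl iodide.

Step 3
Reactants: 4 (2R,4E)-5-iodo-2,4-dimethylpent-4-ene-1,2-diol
Product: 6 (2R)-2-[(2E)-3-iodo-2-methylprop-2-en-1-yl]-2-methyloxirane, via monotosylate 5 (not isolated)
Conditions: NaH (2.2 equiv), THF, 0 °C; then 1-(p-tolylsulfonyl)imidazole (1.05 equiv), 0 °C to rt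
Reagents that add atoms: none
Why: Selective sulfonylation of the primary alkoxide followed by intramolecular Williamson displacement by the tertiary alkoxide (one-flask epoxide formation from a 1,2-diol); the C–O bond at the stereocentre is kept, so the configuration is retained.

Step 4
Reactants: 6 (2R)-2-[(2E)-3-iodo-2-methylprop-2-en-1-yl]-2-methyloxirane
Product: 7 (2S,4E)-2-hydroperoxy-5-iodo-2,4-dimethylpent-4-en-1-ol
Conditions: anhydrous H2O2 in Et2O (excess), H3PMo12O40 (2 mol%), Et2O, rt
Reagents that add atoms: hydrogen peroxide, OO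
Why: Acid-catalysed perhydrolysis of a 2,2-disubstituted epoxide, in which H2O2 attacks the tertiary carbon of the activated epoxide with inversion; this sets the O1–C6 bond and the C6 configuration of the target.

Step 5
Reactants: 7 (2S,4E)-2-hydroperoxy-5-iodo-2,4-dimethylpent-4-en-1-ol; 8 (2E)-penta-2,4-dienal
Product: 9 (3S)-3-{[(2S,4E)-1-hydroxy-5-iodo-2,4-dimethylpent-4-en-2-yl]peroxy}pent-4-enal
Conditions: (S)-2-{bis[3,5-bis(trifluoromethyl)phenyl][(trimethylsilyl)oxy]methyl}pyrrolidine (20 mol%), PhMe, −20 °C, no acid additive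
Reagents that add atoms: none
Why: Iminium-catalysed asymmetric β-peroxidation (oxa-Michael addition) of an enal by a tertiary hydroperoxide, which should add 1,4 as in nucleophilic epoxidation of dienals and from the face of the (E)-iminium opposite to the C2 substituent of the (S)-catalyst, giving the (3S) centre.

Step 6
Reactants: 9 (3S)-3-{[(2S,4E)-1-hydroxy-5-iodo-2,4-dimethylpent-4-en-2-yl]peroxy}pent-4-enal
Product: 10 (3S)-3-{[(2S,4E)-1-hydroxy-5-iodo-2,4-dimethylpent-4-en-2-yl]peroxy}pent-4-enoic acid
Conditions: NaClO2, NaH2PO4, 2-methylbut-2-ene (excess), t-BuOH/H2O, 0 °C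
Reagents that add atoms: sodium chlorite, [Na+].[O-]Cl=O
Why: Pinnick oxidation converts the aldehyde to the acid under buffered, weakly acidic conditions that should spare the dialkyl peroxide, the primary alcohol and both alkenes (HOCl is scavenged) and cannot trigger base-induced loss of the β-peroxy group.

Step 7
Reactants: 10 (3S)-3-{[(2S,4E)-1-hydroxy-5-iodo-2,4-dimethylpent-4-en-2-yl]peroxy}pent-4-enoic acid
Product: 11 methyl (3S)-3-{[(2S,4E)-1-hydroxy-5-iodo-2,4-dimethylpent-4-en-2-yl]peroxy}pent-4-enoate
Conditions: Me3SiCHN2 (1.5 equiv), PhMe/MeOH 4:1, 0 °C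
Reagents that add atoms: (trimethylsilyl)diazomethane, C[Si](C)(C)C=[N+]=[N-]
Why: Base-free O-methylation of the carboxylic acid by in situ diazomethane, chosen because the β-peroxy ester would not tolerate basic esterification.

Step 8
Reactants: 11 methyl (3S)-3-{[(2S,4E)-1-hydroxy-5-iodo-2,4-dimethylpent-4-en-2-yl]peroxy}pent-4-enoate
Product: 13 methyl (3S)-3-{[(2S,4E)-1,5-diiodo-2,4-dimethylpent-4-en-2-yl]peroxy}pent-4-enoate, via triflate 12 (not isolated)
Conditions: (CF3SO2)2O (1.2 equiv), 2,6-lutidine (1.5 equiv), CH2Cl2, −78 °C; then Bu4NI (3 equiv), −78 °C to rt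
Reagents that add atoms: tetrabutylammonium iodide, CCCC[N+](CCCC)(CCCC)CCCC.[I-]
Why: Triflation of the primary alcohol and SN2 displacement by iodide; the β-carbon is quaternary so elimination is impossible, the electron-poor β-peroxy group disfavours ionisation, and no stereocentre is touched.

Step 9
Reactants: 13 methyl (3S)-3-{[(2S,4E)-1,5-diiodo-2,4-dimethylpent-4-en-2-yl]peroxy}pent-4-enoate; 14 1-phenyl-2-butyne (but-2-yn-1-ylbenzene)
Product: 16 methyl (3S)-3-{[(2S,4E,6E)-1-iodo-2,4,6-trimethyl-8-phenylocta-4,6-dien-2-yl]peroxy}pent-4-enoate, via alkenylzirconocene 15 (not isolated)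
Conditions: 14, Cp2Zr(H)Cl, THF, 40 °C (equilibration), clear solution decanted from undissolved Cp2Zr(H)Cl; then 13, ZnCl2 (0.3 equiv), Pd(PPh3)4 (5 mol%), THF, rt
Reagents that add atoms: none
Why: Syn hydrozirconation should place zirconium on the methyl-bearing alkyne carbon after equilibration, and ZnCl2-assisted Negishi coupling with zerovalent palladium joins 15 to the C(sp2)–I bond of 13 with retention of both alkene geometries, the neopentyl-type C(sp3)–I bond being far slower in oxidative addition and the dialkyl peroxide being tolerated.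

Step 10
Reactants: 16 methyl (3S)-3-{[(2S,4E,6E)-1-iodo-2,4,6-trimethyl-8-phenylocta-4,6-dien-2-yl]peroxy}pent-4-enoate
Product: 17 methyl 2-[(3S,4R,6R)-4,6-dimethyl-6-[(2E,4E)-2,4-dimethyl-6-phenylhexa-2,4-dien-1-yl]-1,2-dioxan-3-yl]acetate
Conditions: Bu3SnH (1.2 equiv, syringe pump), Et3B (0.2 equiv)/air, PhMe (0.005 M), −40 °C
Reagents that add atoms: none
Why: Proposed new method: Bu3Sn• abstracts iodine from C5, the β-peroxyalkyl radical adds to C4 (the inner carbon of the vinyl group on C3), and the exocyclic primary radical takes H from Bu3SnH to become the C4 methyl group. The closest known reaction types are the 6-exo cyclisation of hept-6-enyl radicals and the Ueno–Stork cyclisation of β-oxygenated alkyl radicals; a carbon-radical closure through an O–O tether is not established. The 1,2-dioxane closes in the 6-exo-trig mode, the 7-endo mode being disfavoured for a terminal alkene. C4 is set by a chair-like transition state with the C3 CH2CO2Me group and the forming C4–CH2• bond equatorial (3,4-trans); the same chair puts the larger C6 substituent equatorial and the C6 methyl axial, so the preset C3 and C6 centres reinforce each other. The closure must outrun homolytic substitution of the C5 radical at O1 (epoxide formation with O–O cleavage), 1,5-hydrogen transfer from the allylic C3–H, and premature reduction. The quaternary C6 (gem-dialkyl effect), the two short C–O bonds of the tether, low temperature and a low stationary tin hydride concentration are relied on for this.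

**Compound list**

1 | (S)-2-methylglycidol, [(2S)-2-methyloxiran-2-yl]methanol | C[C@]1(CO)CO1 | starting material
2 | (2R)-2-methylpent-4-yne-1,2-diol | C#CC[C@@](C)(O)CO | intermediate
3 | [(1E,4R)-4,5-bis(dimethylalumanyloxy)-2,4-dimethylpent-1-en-1-yl]dimethylalane (alkenylalane) | C[Al](C)OC[C@](C)(O[Al](C)C)C/C(C)=C/[Al](C)C | intermediate
4 | (2R,4E)-5-iodo-2,4-dimethylpent-4-ene-1,2-diol | OC[C@](C)(O)C/C(C)=C/I | intermediate
5 | sodium (2R,4E)-5-iodo-2,4-dimethyl-1-(tosyloxy)pent-4-en-2-olate (monotosylate) | Cc1ccc(cc1)S(=O)(=O)OC[C@](C)([O-])C/C(C)=C/I.[Na+] | intermediate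
6 | (2R)-2-[(2E)-3-iodo-2-methylprop-2-en-1-yl]-2-methyloxirane | C[C@@]1(C/C(C)=C/I)CO1 | intermediate
7 | (2S,4E)-2-hydroperoxy-5-iodo-2,4-dimethylpent-4-en-1-ol | OC[C@@](C)(OO)C/C(C)=C/I | intermediate
8 | (2E)-penta-2,4-dienal | C=C/C=C/C=O | starting material
9 | (3S)-3-{[(2S,4E)-1-hydroxy-5-iodo-2,4-dimethylpent-4-en-2-yl]peroxy}pent-4-enal | O=CC[C@@H](C=C)OO[C@@](C)(C/C(C)=C/I)CO | intermediate
10 | (3S)-3-{[(2S,4E)-1-hydroxy-5-iodo-2,4-dimethylpent-4-en-2-yl]peroxy}pent-4-enoic acid | OC(=O)C[C@@H](C=C)OO[C@@](C)(C/C(C)=C/I)CO | intermediate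
11 | methyl (3S)-3-{[(2S,4E)-1-hydroxy-5-iodo-2,4-dimethylpent-4-en-2-yl]peroxy}pent-4-enoate | COC(=O)C[C@@H](C=C)OO[C@@](C)(C/C(C)=C/I)CO | intermediate
12 | methyl (3S)-3-{[(2S,4E)-5-iodo-2,4-dimethyl-1-(trifluoromethylsulfonyloxy)pent-4-en-2-yl]peroxy}pent-4-enoate (triflate) | COC(=O)C[C@@H](C=C)OO[C@@](C)(C/C(C)=C/I)COS(=O)(=O)C(F)(F)F | intermediate
13 | methyl (3S)-3-{[(2S,4E)-1,5-diiodo-2,4-dimethylpent-4-en-2-yl]peroxy}pent-4-enoate | COC(=O)C[C@@H](C=C)OO[C@@](C)(C/C(C)=C/I)CI | intermediate
14 | 1-phenyl-2-butyne (but-2-yn-1-ylbenzene) | CC#CCc1ccccc1 | starting material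
15 | chloridobis(cyclopentadienyl)[(2E)-4-phenylbut-2-en-2-yl]zirconium (alkenylzirconocene) | Cl[Zr](C1C=CC=C1)(C1C=CC=C1)/C(C)=C/Cc1ccccc1 | intermediate
16 | methyl (3S)-3-{[(2S,4E,6E)-1-iodo-2,4,6-trimethyl-8-phenylocta-4,6-dien-2-yl]peroxy}pent-4-enoate | COC(=O)C[C@@H](C=C)OO[C@@](C)(C/C(C)=C/C(C)=C/Cc1ccccc1)CI | intermediate
17 | methyl 2-[(3S,4R,6R)-4,6-dimethyl-6-[(2E,4E)-2,4-dimethyl-6-phenylhexa-2,4-dien-1-yl]-1,2-dioxan-3-yl]acetate | COC(=O)C[C@@H]1OO[C@@](C)(C/C(C)=C/C(C)=C/Cc2ccccc2)C[C@H]1C | target

**Step count and risks**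

Total step count: 10. Longest linear sequence: 10 steps (1 to 17; 8 and 14 are purchased).

Steps most likely to fail:

1. Step 10 (Proposed new method). After iodine abstraction the C5 radical may substitute homolytically at O1 (three-membered transition state, O–O cleavage) or take the allylic C3–H by 1,5-hydrogen transfer faster than it closes the ring; it may also be reduced before cyclising, and the chair preference that sets C4 could be modest. Fallback, known chemistry, ring-closing metathesis at the same bond; it sets out from 7 and comes back at 17. Hydroperoxide 7 is added to (2E)-4-methylpenta-2,4-dienal under the conditions of step 5 to give (3S)-3-{[(2S,4E)-1-hydroxy-5-iodo-2,4-dimethylpent-4-en-2-yl]peroxy}-4-methylpent-4-enal F1. Pinnick oxidation gives the corresponding pent-4-enoic acid F2 and Me3SiCHN2 its methyl ester F3. Dess–Martin oxidation of the primary alcohol gives the 1-oxo compound F4, and Wittig methylenation (Ph3P=CH2, THF, −78 °C) gives the bis-allylic peroxide F5. Ring-closing metathesis with the second-generation Grubbs catalyst (H2IMes)(PCy3)Cl2Ru=CHPh, a catalyst class that tolerates dialkyl peroxides, forms C4=C5 and gives the 3,6-dihydro-1,2-dioxine F6. Diimide (KO2CN=NCO2K, AcOH) saturates the ring alkene without O–O cleavage to give the iodo-dioxane F7; the facial selectivity of this reduction is uncertain, so C4 epimers may have to be separated. Coupling of F7 with 15 as in step 9 gives 17.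

2. Step 5. The hydroperoxide may add at the remote diene terminus, the β-peroxy enamine may collapse to an epoxide with O–O cleavage, the hydroxy hydroperoxide may acetalise with the aldehyde, or catalyst control may be weak. Fallback: sets out from 7 and comes back at 11. Base-mediated conjugate addition of 7 to methyl (2E)-penta-2,4-dienoate (Cs2CO3 cat., CF3CH2OH, 0 °C) gives ester 11 directly, without the aldehyde and acid stages, together with its C3 epimer, methyl (3R)-3-{[(2S,4E)-1-hydroxy-5-iodo-2,4-dimethylpent-4-en-2-yl]peroxy}pent-4-enoate F8. The two diastereomers are separated by chromatography, and F8 can be recycled through base-induced retro-addition.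

3. Step 8. Substitution at the neopentyl-type carbon may be slow, which would allow ionisation of the triflate with participation of the O–O group and skeletal rearrangement. Fallback: sets out from 11 and comes back at 17. Alcohol 11 is coupled first with 15 (step 9 conditions, one extra equivalent of 15 for the free hydroxyl) to give methyl (3S)-3-{[(2S,4E,6E)-1-hydroxy-2,4,6-trimethyl-8-phenylocta-4,6-dien-2-yl]peroxy}pent-4-enoate F9. Acylation with 1,1'-thiocarbonyldiimidazole gives its O-alkyl imidazole-1-carbothioate F10. Barton–McCombie C–O scission of F10 with (Me3Si)3SiH/AIBN (PhMe, 80 °C) generates the same C5 radical without any substitution at that carbon, and the radical closes to 17 as in step 10.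

Further compounds
F1 | step 10 | (3S)-3-{[(2S,4E)-1-hydroxy-5-iodo-2,4-dimethylpent-4-en-2-yl]peroxy}-4-methylpent-4-enal | O=CC[C@@H](C(C)=C)OO[C@@](C)(C/C(C)=C/I)CO
F2 | step 10 | (3S)-3-{[(2S,4E)-1-hydroxy-5-iodo-2,4-dimethylpent-4-en-2-yl]peroxy}-4-methylpent-4-enoic acid | OC(=O)C[C@@H](C(C)=C)OO[C@@](C)(C/C(C)=C/I)CO
F3 | step 10 | methyl (3S)-3-{[(2S,4E)-1-hydroxy-5-iodo-2,4-dimethylpent-4-en-2-yl]peroxy}-4-methylpent-4-enoate | COC(=O)C[C@@H](C(C)=C)OO[C@@](C)(C/C(C)=C/I)CO
F4 | step 10 | methyl (3S)-3-{[(2S,4E)-5-iodo-2,4-dimethyl-1-oxopent-4-en-2-yl]peroxy}-4-methylpent-4-enoate | COC(=O)C[C@@H](C(C)=C)OO[C@@](C)(C/C(C)=C/I)C=O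
F5 | step 10 | methyl (3S)-3-{[(3S,5E)-6-iodo-3,5-dimethylhexa-1,5-dien-3-yl]peroxy}-4-methylpent-4-enoate | COC(=O)C[C@@H](C(C)=C)OO[C@@](C)(C/C(C)=C/I)C=C
F6 | step 10 | methyl 2-[(3S,6S)-6-[(2E)-3-iodo-2-methylprop-2-en-1-yl]-4,6-dimethyl-3,6-dihydro-1,2-dioxin-3-yl]acetate | COC(=O)C[C@@H]1OO[C@@](C)(C/C(C)=C/I)C=C1C
F7 | step 10 | methyl 2-[(3S,4R,6R)-6-[(2E)-3-iodo-2-methylprop-2-en-1-yl]-4,6-dimethyl-1,2-dioxan-3-yl]acetate | COC(=O)C[C@@H]1OO[C@@](C)(C/C(C)=C/I)C[C@H]1C
F8 | step 5 | methyl (3R)-3-{[(2S,4E)-1-hydroxy-5-iodo-2,4-dimethylpent-4-en-2-yl]peroxy}pent-4-enoate | COC(=O)C[C@H](C=C)OO[C@@](C)(C/C(C)=C/I)CO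
F9 | step 8 | methyl (3S)-3-{[(2S,4E,6E)-1-hydroxy-2,4,6-trimethyl-8-phenylocta-4,6-dien-2-yl]peroxy}pent-4-enoate | COC(=O)C[C@@H](C=C)OO[C@@](C)(C/C(C)=C/C(C)=C/Cc1ccccc1)CO
F10 | step 8 | O-{(2S,4E,6E)-2-{[(3S)-5-methoxy-5-oxopent-1-en-3-yl]peroxy}-2,4,6-trimethyl-8-phenylocta-4,6-dien-1-yl} 1H-imidazole-1-carbothioate | COC(=O)C[C@@H](C=C)OO[C@@](C)(C/C(C)=C/C(C)=C/Cc1ccccc1)COC(=S)n1ccnc1
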